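**Plan**
- Retrosynthesis: the four O-methyl ethers are restored and the CH2CH2 bridge between C4 of the para-phenylene ring B and C1 of catechol ring C is taken back to an alkyne. One alkyne carbon and one aryl–C bond are then removed, which leaves an 18-membered diaryl ketone.
- Enabling feature: as a C=O, that bridge sits para to the ring B carbon bearing the A–O–B ether oxygen. The same carbonyl therefore first activates this carbon for fluoride displacement and then takes up the extra carbon.
- Further cuts: A–O–B ether (SNAr), carbonyl–ring B bond (Grignard addition), C–O–D ether (Ullmann coupling), A–D CH2CH2 bridge (Wittig reaction, hydrogenation).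
- Forward order: rings A and D are joined as a bibenzyl, ring C is attached through oxygen and ring B through the carbonyl. The 18-membered ring closes at A–O–B, is expanded to the 19-membered alkyne, then reduced and demethylated.
- Stereochemistry: the target has no stereocentre. The alkene geometry of step 3 and the racemic carbinol of step 6 are erased in steps 4 and 7.

Key step: step 10

Remark: the macrocycle is assumed to be conformationally mobile and is treated as achiral; 4-fluorophenylmagnesium bromide (the Grignard reagent of 1-bromo-4-fluorobenzene) is taken as its commercial THF solution.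

**Step 1**
Reactants: 1 3-hydroxy-4,5-dimethoxybenzaldehyde
Product: 2 3,4-dimethoxy-5-(methoxymethoxy)benzaldehyde
Conditions: MOMCl, K2CO3, acetone, 0 °C to rt
Reagents that add atoms: chloromethyl methyl ether, COCCl
Why: Williamson-type O-alkylation of the phenoxide masks the ring A phenol as a methoxymethyl acetal, which should survive base, hydrogenation, copper catalysis, Grignard addition and MnO2 and later be cleaved by acid without touching the methyl ethers.

**Step 2**
Reactants: 3 3-hydroxybenzyl alcohol
Product: 4 (3-hydroxybenzyl)triphenylphosphonium bromide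
Conditions: PPh3·HBr, MeCN, reflux
Reagents that add atoms: triphenylphosphine hydrobromide, Br.c1ccc(cc1)P(c1ccccc1)c1ccccc1
Why: Acid-mediated benzylic substitution of the protonated alcohol by triphenylphosphine should give the phosphonium salt in one operation and leave the ring D phenol free.

**Step 3**
Reactants: 4 (3-hydroxybenzyl)triphenylphosphonium bromide; 2 3,4-dimethoxy-5-(methoxymethoxy)benzaldehyde
Product: 6 3-[2-[3,4-dimethoxy-5-(methoxymethoxy)phenyl]ethenyl]phenol (E/Z mixture), via phenoxide ylide 5 (not isolated)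
Conditions: KOtBu (2.2 equiv), THF, 0 °C; then 2, 0 °C to rt; H2O work-up
Reagents that add atoms: none
Why: Wittig olefination of the non-enolizable aldehyde by the semi-stabilized phenoxide ylide should form the A–D two-carbon link as a mixture of alkene isomers, both of which converge in step 4.

**Step 4**
Reactants: 6 3-[2-[3,4-dimethoxy-5-(methoxymethoxy)phenyl]ethenyl]phenol (E/Z mixture)
Product: 7 3-[2-[3,4-dimethoxy-5-(methoxymethoxy)phenyl]ethyl]phenol
Conditions: H2 (1 atm), 10% Pd/C, EtOAc, rt
Reagents that add atoms: none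
Why: Heterogeneous catalytic hydrogenation should saturate both stilbene isomers, while the acetal and aryl ethers are inert under neutral conditions.

**Step 5**
Reactants: 7 3-[2-[3,4-dimethoxy-5-(methoxymethoxy)phenyl]ethyl]phenol; 8 3-bromo-4,5-dimethoxybenzaldehyde
Product: 9 3-[3-[2-[3,4-dimethoxy-5-(methoxymethoxy)phenyl]ethyl]phenoxy]-4,5-dimethoxybenzaldehyde
Conditions: CuI (cat.), N,N-dimethylglycine hydrochloride, Cs2CO3, 1,4-dioxane, 100 °C
Reagents that add atoms: none
Why: Amino acid-promoted Ullmann diaryl ether coupling should join the only free phenol (ring D) to the ring C bromide, since the aldehyde has no α-hydrogen and the methoxymethyl ether is stable to base.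

**Step 6**
Reactants: 9 3-[3-[2-[3,4-dimethoxy-5-(methoxymethoxy)phenyl]ethyl]phenoxy]-4,5-dimethoxybenzaldehyde; 10 4-fluorophenylmagnesium bromide
Product: 11 (4-fluorophenyl)[3-[3-[2-[3,4-dimethoxy-5-(methoxymethoxy)phenyl]ethyl]phenoxy]-4,5-dimethoxyphenyl]methanol (racemic)
Conditions: THF, 0 °C; H2O quench
Reagents that add atoms: none
Why: Grignard 1,2-addition to the aromatic aldehyde should attach ring B, and the carbinol stereocentre forms without control as a racemate that is erased in step 7.

**Step 7**
Reactants: 11 (4-fluorophenyl)[3-[3-[2-[3,4-dimethoxy-5-(methoxymethoxy)phenyl]ethyl]phenoxy]-4,5-dimethoxyphenyl]methanol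
Product: 12 (4-fluorophenyl)[3-[3-[2-[3,4-dimethoxy-5-(methoxymethoxy)phenyl]ethyl]phenoxy]-4,5-dimethoxyphenyl]methanone
Conditions: activated MnO2 (excess), CH2Cl2, rt
Reagents that add atoms: none
Why: MnO2 oxidation of a doubly benzylic alcohol should give the diaryl ketone under neutral conditions that leave the acetal and ethers alone.

**Step 8**
Reactants: 12 (4-fluorophenyl)[3-[3-[2-[3,4-dimethoxy-5-(methoxymethoxy)phenyl]ethyl]phenoxy]-4,5-dimethoxyphenyl]methanone
Product: 13 (4-fluorophenyl)[3-[3-[2-(3-hydroxy-4,5-dimethoxyphenyl)ethyl]phenoxy]-4,5-dimethoxyphenyl]methanone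
Conditions: HCl (cat.), MeOH/THF, 50 °C
Reagents that add atoms: none
Why: Acid-catalysed acetal exchange with methanol should free the ring A phenol, while methyl ethers, diaryl ether, ketone and aryl fluoride do not react.

**Step 9**
Reactants: 13 (4-fluorophenyl)[3-[3-[2-(3-hydroxy-4,5-dimethoxyphenyl)ethyl]phenoxy]-4,5-dimethoxyphenyl]methanone
Product: 14 18-membered macrocyclic diaryl ketone (tetra-O-methyl)
Conditions: Cs2CO3, DMSO, 120 °C, 2 mM (slow addition of 13)
Reagents that add atoms: none
Why: Intramolecular SNAr (addition–elimination through a Meisenheimer intermediate) should close the 18-membered ring at the A–O–B ether, because the para-benzoyl group activates the ring B fluoride and high dilution favours closure over oligomerization.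

**Step 10**
Reactants: 14 18-membered macrocyclic diaryl ketone (tetra-O-methyl)
Product: 18 19-membered macrocyclic diarylalkyne (tetra-O-methyl), via lithium diazo(silyl)alkoxide 15 (not isolated), via diazoalkene 16 (not isolated), via alkylidene carbene 17 (not isolated)
Conditions: TMSCHN2, n-BuLi, THF, −78 °C; then 14, −78 °C to rt
Reagents that add atoms: trimethylsilyldiazomethane, C[Si](C)(C)C=[N+]=[N-]
Why: Proposed new method: lithio(trimethylsilyl)diazomethane adds to the only electrophile, the diaryl ketone, to give alkoxide 15; Peterson-type loss of lithium trimethylsilanolate gives diazoalkene 16 and loss of N2 gives alkylidene carbene 17, in which one aryl ring migrates with its bonding pair to the carbene carbon (Fritsch–Buttenberg–Wiechell shift), so the former carbonyl carbon and the new carbon become the alkyne. The closest known reaction is the Colvin-type conversion of acyclic diaryl ketones into diarylalkynes with this reagent; its use on a macrocyclic ketone, where the shift moves a ring bond, is the new element. The 19-membered ring arises by one-carbon ring expansion of the 18-membered ring through migration of a ring aryl–C bond, not by end-to-end cyclization, and one C–C bond to the new carbon plus one aryl–C bond are formed. No stereocentre is created. Only chemoselectivity is needed; it is secured because the ketone has no α-hydrogen, the methyl and diaryl ethers are inert to the reagent, no C–H bond is placed for 1,5-insertion, and migration of ring B or ring C gives the same alkyne. Loss of N2 and alkyne formation should pay for the strain of the para-phenylene–alkyne rod, which the three meta-linked rings, the two ether oxygens and the remaining CH2CH2 bridge can absorb.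

**Step 11**
Reactants: 18 19-membered macrocyclic diarylalkyne (tetra-O-methyl)
Product: 19 19-membered macrocyclic bis(bibenzyl) tetramethyl ether
Conditions: H2 (1 atm), 10% Pd/C, EtOAc/MeOH, rt
Reagents that add atoms: none
Why: Catalytic hydrogenation of the diarylalkyne to the CH2CH2 bridge should be fast and strain-releasing, and the aryl ethers are not touched.

**Step 12**
Reactants: 19 19-membered macrocyclic bis(bibenzyl) tetramethyl ether
Product: 20 CNP0511668.0 (target)
Conditions: BBr3 (excess), CH2Cl2, −78 °C to rt; H2O quench under argon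
Reagents that add atoms: none
Why: BBr3 demethylation (bromide attack on the methyl group of the boron–ether adduct) should cleave all four aryl methyl ethers to the two catechols, whereas the diaryl ether C–O bonds do not cleave under these conditions.

**Compound list**

Macrocycle numbering used in the names: ring A carries the CH2 at C1, the oxygen to ring B at C3 and oxygen substituents at C4 and C5. Ring C carries the bridge carbon at C1, the oxygen to ring D at C5 and oxygen substituents at C3 and C4. Ring B is 1,4-linked and ring D is 1,3-linked.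

1 | 3-hydroxy-4,5-dimethoxybenzaldehyde | COc1cc(C=O)cc(O)c1OC | starting material
2 | 3,4-dimethoxy-5-(methoxymethoxy)benzaldehyde | COCOc1cc(C=O)cc(OC)c1OC | intermediate
3 | 3-hydroxybenzyl alcohol | OCc1cccc(O)c1 | starting material
4 | (3-hydroxybenzyl)triphenylphosphonium bromide | [Br-].Oc1cccc(C[P+](c2ccccc2)(c2ccccc2)c2ccccc2)c1 | intermediate
5 | potassium 3-[(triphenylphosphoranylidene)methyl]phenolate (phenoxide ylide) | [K+].[O-]c1cccc(C=P(c2ccccc2)(c2ccccc2)c2ccccc2)c1 | intermediate (not isolated)
6 | 3-[2-[3,4-dimethoxy-5-(methoxymethoxy)phenyl]ethenyl]phenol, E/Z mixture (geometry left open) | COCOc1cc(C=Cc2cccc(O)c2)cc(OC)c1OC | intermediate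
7 | 3-[2-[3,4-dimethoxy-5-(methoxymethoxy)phenyl]ethyl]phenol | COCOc1cc(CCc2cccc(O)c2)cc(OC)c1OC | intermediate
8 | 3-bromo-4,5-dimethoxybenzaldehyde | COc1cc(C=O)cc(Br)c1OC | starting material
9 | 3-[3-[2-[3,4-dimethoxy-5-(methoxymethoxy)phenyl]ethyl]phenoxy]-4,5-dimethoxybenzaldehyde | COCOc1cc(CCc2cccc(Oc3cc(C=O)cc(OC)c3OC)c2)cc(OC)c1OC | intermediate
10 | 4-fluorophenylmagnesium bromide (THF solution) | Fc1ccc([Mg]Br)cc1 | starting material
11 | (4-fluorophenyl)[3-[3-[2-[3,4-dimethoxy-5-(methoxymethoxy)phenyl]ethyl]phenoxy]-4,5-dimethoxyphenyl]methanol, racemic | COCOc1cc(CCc2cccc(Oc3cc(C(O)c4ccc(F)cc4)cc(OC)c3OC)c2)cc(OC)c1OC | intermediate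
12 | (4-fluorophenyl)[3-[3-[2-[3,4-dimethoxy-5-(methoxymethoxy)phenyl]ethyl]phenoxy]-4,5-dimethoxyphenyl]methanone | COCOc1cc(CCc2cccc(Oc3cc(C(=O)c4ccc(F)cc4)cc(OC)c3OC)c2)cc(OC)c1OC | intermediate
13 | (4-fluorophenyl)[3-[3-[2-(3-hydroxy-4,5-dimethoxyphenyl)ethyl]phenoxy]-4,5-dimethoxyphenyl]methanone | Oc1cc(CCc2cccc(Oc3cc(C(=O)c4ccc(F)cc4)cc(OC)c3OC)c2)cc(OC)c1OC | intermediate
14 | 18-membered macrocyclic diaryl ketone, tetra-O-methyl: ring A–O–ring B–C(=O)–ring C–O–ring D–CH2CH2–ring A | COc1cc2cc(c1OC)Oc1ccc(cc1)C(=O)c1cc(OC)c(OC)c(c1)Oc1cccc(c1)CC2 | intermediate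
15 | lithium alkoxide adduct of 14 bearing a diazo(trimethylsilyl)methyl group on the former carbonyl carbon, racemic | COc1cc2cc(c1OC)Oc1ccc(cc1)C([O-])(C(=[N+]=[N-])[Si](C)(C)C)c1cc(OC)c(OC)c(c1)Oc1cccc(c1)CC2.[Li+] | intermediate (not isolated)
16 | macrocyclic 1,1-diaryl-2-diazoethene (C=C=N2 in place of the C=O of 14) | COc1cc2cc(c1OC)Oc1ccc(cc1)C(=C=[N+]=[N-])c1cc(OC)c(OC)c(c1)Oc1cccc(c1)CC2 | intermediate (not isolated)
17 | macrocyclic diarylalkylidene carbene (C=C: in place of the C=O of 14) | COc1cc2cc(c1OC)Oc1ccc(cc1)C(=[C])c1cc(OC)c(OC)c(c1)Oc1cccc(c1)CC2 | intermediate (not isolated)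
18 | 19-membered macrocyclic diarylalkyne, tetra-O-methyl: ring A–O–ring B–C≡C–ring C–O–ring D–CH2CH2–ring A | COc1cc2cc(c1OC)Oc1ccc(cc1)C#Cc1cc(OC)c(OC)c(c1)Oc1cccc(c1)CC2 | intermediate
19 | 19-membered macrocyclic bis(bibenzyl) tetramethyl ether: ring A–O–ring B–CH2CH2–ring C–O–ring D–CH2CH2–ring A | COc1cc2cc(c1OC)Oc1ccc(cc1)CCc1cc(OC)c(OC)c(c1)Oc1cccc(c1)CC2 | intermediate
20 | CNP0511668.0, the tetrahydroxy macrocyclic bis(bibenzyl) (achiral) | Oc1cc2cc(c1O)Oc1ccc(cc1)CCc1cc(O)c(O)c(c1)Oc1cccc(c1)CC2 | target

**Step count**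
Total: 12 steps. Longest linear sequence: 11 steps (from 1 through steps 1 and 3 to 12).

**Steps most likely to fail**

Step 10 (ring-expanding aryl shift). The 1,2-aryl shift may be slowed because its transition state must already fit the linear aryl–C≡C–aryl rod into the ring. The carbene or its diazoalkene precursor would then be diverted to protonation, insertion or dimerization. The fallback uses known chemistry and gives up the ring expansion; it sets out from 9 and comes back at 19. The methoxymethyl group of 9 is removed with HCl in MeOH to give 3-[3-[2-(3-hydroxy-4,5-dimethoxyphenyl)ethyl]phenoxy]-4,5-dimethoxybenzaldehyde F1. Its phenol displaces fluoride from 4-fluorobenzaldehyde (K2CO3, DMF, 120 °C) to give the dialdehyde 3-[3-[2-[3-(4-formylphenoxy)-4,5-dimethoxyphenyl]ethyl]phenoxy]-4,5-dimethoxybenzaldehyde F2. Intramolecular McMurry coupling (TiCl4, Zn, pyridine, THF, reflux, high dilution) joins the two formyl carbons to give the 19-membered macrocyclic stilbene tetramethyl ether F3 (drawn as the Z isomer; an E isomer would converge). Hydrogenation over Pd/C then gives 19.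

Step 9 (macrocyclic SNAr). A benzoyl group activates fluoride displacement only moderately, so at the temperature required intermolecular ether formation (oligomerization) may outrun closure of the 18-membered ring. The fallback closes the same ether by copper-mediated coupling instead of addition–elimination; it sets out from 9 and comes back at 14. Addition of 4-bromophenylmagnesium chloride (from 1-bromo-4-iodobenzene and iPrMgCl·LiCl, THF, −20 °C) to 9 gives (4-bromophenyl)[3-[3-[2-[3,4-dimethoxy-5-(methoxymethoxy)phenyl]ethyl]phenoxy]-4,5-dimethoxyphenyl]methanol F4. MnO2 oxidation gives (4-bromophenyl)[3-[3-[2-[3,4-dimethoxy-5-(methoxymethoxy)phenyl]ethyl]phenoxy]-4,5-dimethoxyphenyl]methanone F5. HCl in MeOH gives (4-bromophenyl)[3-[3-[2-(3-hydroxy-4,5-dimethoxyphenyl)ethyl]phenoxy]-4,5-dimethoxyphenyl]methanone F6. Intramolecular Ullmann etherification (CuI, N,N-dimethylglycine hydrochloride, Cs2CO3, 1,4-dioxane, 100 °C, high dilution) then gives 14.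

Step 5 (Ullmann coupling). Coupling at the bromide flanked by an ortho-methoxy group may be sluggish, so that protodebromination or base-induced disproportionation of the aldehyde takes over. The fallback reverses the polarity of ring C and couples oxidatively at room temperature; it sets out from 8 and comes back at 9. Miyaura borylation of 8 (B2pin2, Pd(dppf)Cl2, KOAc, 1,4-dioxane, 90 °C) gives 3,4-dimethoxy-5-(4,4,5,5-tetramethyl-1,3,2-dioxaborolan-2-yl)benzaldehyde F7. Oxidative cleavage of the pinacol ester (NaIO4, NH4OAc, acetone/H2O) gives (5-formyl-2,3-dimethoxyphenyl)boronic acid F8. Chan–Lam coupling of F8 with phenol 7 (Cu(OAc)2, pyridine, 4 Å molecular sieves, CH2Cl2, air, rt) then gives 9.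

**Further compounds**
F1 | step 10 | 3-[3-[2-(3-hydroxy-4,5-dimethoxyphenyl)ethyl]phenoxy]-4,5-dimethoxybenzaldehyde | Oc1cc(CCc2cccc(Oc3cc(C=O)cc(OC)c3OC)c2)cc(OC)c1OC
F2 | step 10 | 3-[3-[2-[3-(4-formylphenoxy)-4,5-dimethoxyphenyl]ethyl]phenoxy]-4,5-dimethoxybenzaldehyde | O=Cc1ccc(Oc2cc(CCc3cccc(Oc4cc(C=O)cc(OC)c4OC)c3)cc(OC)c2OC)cc1
F3 | step 10 | 19-membered macrocyclic stilbene tetramethyl ether (Z): ring A–O–ring B–CH=CH–ring C–O–ring D–CH2CH2–ring A | COc1cc2cc(c1OC)Oc1ccc(cc1)/C=C\c1cc(OC)c(OC)c(c1)Oc1cccc(c1)CC2
F4 | step 9 | (4-bromophenyl)[3-[3-[2-[3,4-dimethoxy-5-(methoxymethoxy)phenyl]ethyl]phenoxy]-4,5-dimethoxyphenyl]methanol, racemic | COCOc1cc(CCc2cccc(Oc3cc(C(O)c4ccc(Br)cc4)cc(OC)c3OC)c2)cc(OC)c1OC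
F5 | step 9 | (4-bromophenyl)[3-[3-[2-[3,4-dimethoxy-5-(methoxymethoxy)phenyl]ethyl]phenoxy]-4,5-dimethoxyphenyl]methanone | COCOc1cc(CCc2cccc(Oc3cc(C(=O)c4ccc(Br)cc4)cc(OC)c3OC)c2)cc(OC)c1OC
F6 | step 9 | (4-bromophenyl)[3-[3-[2-(3-hydroxy-4,5-dimethoxyphenyl)ethyl]phenoxy]-4,5-dimethoxyphenyl]methanone | Oc1cc(CCc2cccc(Oc3cc(C(=O)c4ccc(Br)cc4)cc(OC)c3OC)c2)cc(OC)c1OC
F7 | step 5 | 3,4-dimethoxy-5-(4,4,5,5-tetramethyl-1,3,2-dioxaborolan-2-yl)benzaldehyde | COc1cc(C=O)cc(B2OC(C)(C)C(C)(C)O2)c1OC
F8 | step 5 | (5-formyl-2,3-dimethoxyphenyl)boronic acid | COc1cc(C=O)cc(B(O)O)c1OC
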